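The route rests on tying C4 and C5 together through sulfur: the oxa-bridged nine-membered ring (furanone O, C3, C4, C5, C6–C10) is first made one atom larger, as a ten-membered 1-oxa-4-thiacyclodecane closed by simple thiolate alkylation, and a Ramberg–Bäcklund ring contraction of its α-chloro sulfone then extrudes SO2 and leaves the ring-cis, trisubstituted C4=C5 alkene that conjugates with the 3(2H)-furanone. The precursor already holds the furanone, whose quaternary C10 comes from (S)-lactic acid by Seebach alkylation, and the ribo-configured C6–C7–C8 triad, which is C2–C3–C4 of diacetone-D-glucose after 3-C-branching.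

Key step: step 18

Remark on numbering: germacrane numbers are used (C1 ketone, C2=C3 furanone alkene, C4=C5, C6 lactone carbinol, C7, C8 ester carbinol, C9, C10 quaternary, C11–C13 lactone, C14 methyl, C15 CH2OH). The target is read as 6S,7R,8R,10R with a cis-fused 6,12-lactone.
Remark on C4: C4 is a stereocentre in 15–28 that step 18 destroys; it is carried as a mixture of epimers. Lactol 19 is a mixture of anomers.

Step 1
Reactants: 1 1,2:5,6-di-O-isopropylidene-α-D-glucofuranose
Product: 2 1,2:5,6-di-O-isopropylidene-α-D-ribo-hexofuranos-3-ulose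
Conditions: Dess–Martin periodinane, CH2Cl2, rt
Reagents that add atoms: none
Why: Dess–Martin oxidation of the only free hydroxyl should give the 3-ketone without touching a stereocentre.

Step 2
Reactants: 2 the 3-ulose; 3 tert-butyl 2-(diethoxyphosphoryl)acetate
Product: 4 tert-butyl 2-(3-deoxy-1,2:5,6-di-O-isopropylidene-α-D-ribo-hexofuranos-3-ylidene)acetate (E/Z)
Conditions: NaH, THF, 0 °C → rt
Reagents that add atoms: none
Why: Horner–Wadsworth–Emmons olefination brings in C11–C12 as a tert-butyl ester; the alkene geometry is irrelevant because the alkene is reduced next.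

Step 3
Reactants: 4 the alkylidene ester
Product: 5 3-C-(tert-butoxycarbonylmethyl)-3-deoxy-1,2:5,6-di-O-isopropylidene-α-D-allofuranose
Conditions: H2 (1 atm), Pd/C, EtOAc, rt
Reagents that add atoms: none
Why: Heterogeneous hydrogenation should deliver hydrogen from the convex β-face of the cis-fused acetonide–furanose, which puts the branch α (D-allo) and sets C7 cis to the C6 and C8 oxygens.

Step 4
Reactants: 5 the allo ester
Product: 7 3-C-(tert-butoxycarbonylmethyl)-3-deoxy-1,2-O-isopropylidene-α-D-ribofuranose, via aldehyde 6 (not isolated)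
Conditions: H5IO6, EtOAc, rt; then NaBH4, EtOH, 0 °C
Reagents that add atoms: none
Why: Periodic acid should hydrolyse only the terminal 5,6-acetonide and cleave the freed glycol (glycol fission), and borohydride reduction gives the primary alcohol that becomes C9.

Step 5
Reactants: 8 (S)-lactic acid; 9 pivalaldehyde
Product: 10 (2S,5S)-2-tert-butyl-5-methyl-1,3-dioxolan-4-one
Conditions: TsOH (cat.), H2SO4 (cat.), pentane, reflux, Dean–Stark; crystallisation of the cis isomer
Reagents that add atoms: none
Why: Acid-catalysed acetalisation (self-regeneration of stereocentres) stores the lactate configuration in the acetal centre, cis to the methyl group.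

Step 6
Reactants: 7 the primary alcohol
Product: 11 5-O-trifluoromethanesulfonate of 7
Conditions: Tf2O, pyridine, CH2Cl2, −30 °C
Reagents that add atoms: trifluoromethanesulfonic anhydride, O=S(=O)(OS(=O)(=O)C(F)(F)F)C(F)(F)F
Why: Sulfonylation of the single hydroxyl; a triflate is chosen because the β-branched, β-oxygenated C9 needs a very good leaving group.

Step 7
Reactants: 11 the triflate; 10 the dioxolanone
Product: 12 (2S,5R)-2-tert-butyl-5-methyl-1,3-dioxolan-4-one carrying at C5 the 5-deoxy-ribofuranos-5-yl residue of 7 (C9–C10 bond)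
Conditions: 10, LDA, THF, −78 °C; then 11, DMPU, −78 → −45 °C
Reagents that add atoms: none
Why: Seebach alkylation of the lithium enolate should occur anti to the tert-butyl group, so C9 takes the place of the lactate hydrogen with retention and C10 is set R.

Step 8
Reactants: 12 the alkylated dioxolanone
Product: 13 (R)-2-hydroxy-N-methoxy-N,2-dimethylpropanamide carrying at C3 the ribofuranos-4-yl residue (Weinreb amide, free C10 hydroxyl)
Conditions: MeNH(OMe)·HCl, i-PrMgCl, THF, −20 → 0 °C
Reagents that add atoms: N,O-dimethylhydroxylamine hydrochloride, CNOC.Cl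
Why: Aminolysis of the activated acylal carbonyl by the magnesium amide (Weinreb amide formation) releases pivalaldehyde and the tertiary alcohol, while the hindered tert-butyl ester should not react at this temperature.

Step 9
Reactants: 14 (±)-but-3-yne-1,2-diol
Product: 15 (±)-1-(tert-butyldiphenylsilyloxy)but-3-yn-2-ol
Conditions: TBDPSCl, imidazole, CH2Cl2, 0 °C
Reagents that add atoms: tert-butyl(chloro)diphenylsilane, CC(C)(C)[Si](Cl)(c1ccccc1)c1ccccc1
Why: The bulky silyl chloride should silylate the primary hydroxyl selectively (silyl ether formation).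

Step 10
Reactants: 13 the Weinreb amide; 15 the alkyne
Product: 17 (R)-2-methyl-3(2H)-furanone carrying at C2 the ribofuranosylmethyl group and at C5 a CH(OH)CH2OTBDPS group, via hydroxy ynone 16 (not isolated)
Conditions: 15 (3 equiv), n-BuLi (6 equiv), THF, −78 °C; 13, −78 → −20 °C; NH4Cl; crude in PhMe, Ph3PAuNTf2 (3 mol %), rt
Reagents that add atoms: none
Why: Acetylide addition to the Weinreb amide stops at the ynone, and gold activation should induce 5-endo-dig attack of the tertiary C10 hydroxyl on C3 (hydroxy-ynone cycloisomerisation) to give the 3(2H)-furanone.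

Step 11
Reactants: 17 the furanone carbinol
Product: 18 the corresponding C4 chloride
Conditions: PPh3, CCl4, CH2Cl2, 0 °C → rt
Reagents that add atoms: tetrachloromethane, ClC(Cl)(Cl)Cl
Why: Appel reaction turns the secondary carbinol next to the furanone into the chloride that later serves as the electrophile; its configuration is irrelevant.

Step 12
Reactants: 18 the chloride
Product: 19 bicyclic lactone lactol (6,12-lactone closed on O6; C5 as hemiacetal with O8)
Conditions: TFA/H2O (4:1), 0 °C → rt
Reagents that add atoms: none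
Why: Acid hydrolysis removes the 1,2-acetonide and the tert-butyl group, and the acid should lactonise onto the cis O6, which differentiates O6 (lactone) from O8 (lactol ring oxygen).

Step 13
Reactants: 19 the lactone lactol
Product: 20 lactone diol (primary C5 hydroxyl, secondary C8 hydroxyl)
Conditions: NaBH4, EtOH, −10 °C, short reaction time; AcOH quench
Reagents that add atoms: none
Why: Borohydride should reduce only the open aldehyde form of the lactol, since the lactone and the vinylogous ester are much less electrophilic, and the cold acidic quench avoids acyl migration to O8.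

Step 14
Reactants: 20 the diol
Product: 21 C5 thioacetate
Conditions: AcSH, PPh3, DIAD, THF, 0 °C
Reagents that add atoms: thioacetic acid, CC(=O)S
Why: The Mitsunobu reaction is selective for the primary hydroxyl and brings in the sulfur at C5.

Step 15
Reactants: 21 the thioacetate
Product: 22 8-O-triethylsilyl ether of 21
Conditions: TESOTf, 2,6-lutidine, CH2Cl2, −78 °C
Reagents that add atoms: triethylsilyl trifluoromethanesulfonate, CC[Si](CC)(CC)OS(=O)(=O)C(F)(F)F
Why: Silylation blocks O8 so that it can neither translactonise nor act as a nucleophile in the basic steps that follow.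

Step 16
Reactants: 22 the silyl ether
Product: 24 ten-membered cyclic sulfide (ring: furanone O, C3, C4, S, C5–C10), via thiol 23 (not isolated)
Conditions: K2CO3, degassed MeOH/THF, 0.002 M, 0 °C → rt
Reagents that add atoms: none
Why: Methanolysis of the thioacetate frees the thiolate, which should displace the activated secondary chloride at C4 (SN2 thioether macrocyclisation under high dilution); the C4 centre formed is destroyed later.

Step 17
Reactants: 24 the cyclic sulfide
Product: 26 α-chloro sulfone (chlorine at C4), via α-chloro sulfide 25 (not isolated)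
Conditions: NCS, CCl4, 0 °C; then m-CPBA, CH2Cl2, 0 °C → rt
Reagents that add atoms: N-chlorosuccinimide, O=C1CCC(=O)N1Cl; m-chloroperbenzoic acid, OOC(=O)c1cccc(Cl)c1
Why: Pummerer-type α-chlorination of the sulfide followed by peracid oxidation at sulfur gives the α-chloro sulfone, and the electron-poor furanone alkene should not be epoxidised.

Step 18
Reactants: 26 the α-chloro sulfone
Product: 30 nine-membered furanone lactone (11,13-dihydro, 8-O-TES, 15-O-TBDPS), via seco hydroxy acid salt 27 (not isolated), via episulfone 28 (not isolated), via ring-contracted hydroxy acid salt 29 (not isolated)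
Conditions: LiOH·H2O, THF/H2O, 0 °C; PhMe azeotrope; KOt-Bu, THF, −78 → −10 °C; AcOH, then PPTS (cat.), CH2Cl2, rt
Reagents that add atoms: none
Why: Ramberg–Bäcklund reaction: hydroxide first opens the γ-lactone to 27 so that O6 is a hydroxyl or alkoxide that cannot be expelled when KOt-Bu deprotonates C5; the C5 carbanion then displaces chloride from C4 by 3-exo-tet closure to episulfone 28, which loses SO2 cheletropically to give alkene 29, and acidification re-closes the lactone by 5-exo-trig lactonisation. The closest known reaction type is the base-induced ring contraction of cyclic α-halo sulfones to cycloalkenes, which is established for medium rings. No stereocentre is formed: the alkene can only be ring-cis in a nine-membered ring, which is the required geometry (C3 and C6 cis), and C6, C7, C8 and C10 are not touched. The step needs carbanion formation at C5 without β-elimination of the C6 oxygen and without attack on the furanone; the temporary saponification, the fully substituted C4 and C10 and the low temperature should secure this, and a regioisomeric chloride at C5 would converge on the same alkene.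

Step 19
Reactants: 30 the dihydro lactone
Product: 32 α-methylene lactone (8-O-TES, 15-O-TBDPS), via Mannich base 31 (not isolated)
Conditions: LiHMDS, THF, −78 °C; CH2=NMe2+ I−, −78 → 0 °C; MeI, CH2Cl2/MeOH, rt; aq. NaHCO3
Reagents that add atoms: Eschenmoser's salt, C=[N+](C)C.[I-]
Why: Kinetic lactone enolate formation and Mannich reaction, then N-methylation and elimination, should install the exocyclic methylene (α-methylenation of a lactone).

Step 20
Reactants: 32 the α-methylene lactone
Product: 33 C8 alcohol (15-O-TBDPS)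
Conditions: PPTS, MeOH/CH2Cl2, 0 °C
Reagents that add atoms: none
Why: Mild acid methanolysis should remove the triethylsilyl ether while the more robust TBDPS ether stays.

Step 21
Reactants: 33 the C8 alcohol; 34 (E)-2-methylbut-2-enoyl chloride (tigloyl chloride)
Product: 35 8-O-tigloyl ester (15-O-TBDPS)
Conditions: DMAP, pyridine, CH2Cl2, 0 °C → rt
Reagents that add atoms: none
Why: DMAP-catalysed acylation of the secondary alcohol with the acid chloride; the (E)-tiglate is the stable isomer and should be kept.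

Step 22
Reactants: 35 the silyl-protected tiglate
Product: 36 target
Conditions: HF·pyridine, pyridine, THF, 0 °C → rt
Reagents that add atoms: none
Why: Buffered fluoride desilylation should free the C15 hydroxyl without harming the α-methylene lactone, the tiglate or the furanone.

Compound list
1 | 1,2:5,6-di-O-isopropylidene-α-D-glucofuranose | CC1(C)OC[C@@H](O1)[C@H]2O[C@@H]3OC(C)(C)O[C@@H]3[C@H]2O | starting material
2 | 1,2:5,6-di-O-isopropylidene-α-D-ribo-hexofuranos-3-ulose | CC1(C)OC[C@@H](O1)[C@H]2O[C@@H]3OC(C)(C)O[C@@H]3C2=O | intermediate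
3 | tert-butyl 2-(diethoxyphosphoryl)acetate | CCOP(=O)(CC(=O)OC(C)(C)C)OCC | starting material
4 | tert-butyl 2-(3-deoxy-1,2:5,6-di-O-isopropylidene-α-D-ribo-hexofuranos-3-ylidene)acetate (E/Z) | CC1(C)OC[C@@H](O1)[C@H]2O[C@@H]3OC(C)(C)O[C@@H]3C2=CC(=O)OC(C)(C)C | intermediate
5 | 3-C-(tert-butoxycarbonylmethyl)-3-deoxy-1,2:5,6-di-O-isopropylidene-α-D-allofuranose | CC1(C)OC[C@@H](O1)[C@H]2O[C@@H]3OC(C)(C)O[C@@H]3[C@@H]2CC(=O)OC(C)(C)C | intermediate
6 | 3-C-(tert-butoxycarbonylmethyl)-3-deoxy-1,2-O-isopropylidene-α-D-ribo-pentodialdo-1,4-furanose | O=C[C@H]1O[C@@H]2OC(C)(C)O[C@@H]2[C@@H]1CC(=O)OC(C)(C)C | intermediate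
7 | 3-C-(tert-butoxycarbonylmethyl)-3-deoxy-1,2-O-isopropylidene-α-D-ribofuranose | OC[C@H]1O[C@@H]2OC(C)(C)O[C@@H]2[C@@H]1CC(=O)OC(C)(C)C | intermediate
8 | (S)-lactic acid | C[C@H](O)C(=O)O | starting material
9 | pivalaldehyde | CC(C)(C)C=O | starting material
10 | (2S,5S)-2-tert-butyl-5-methyl-1,3-dioxolan-4-one | C[C@@H]1O[C@H](C(C)(C)C)OC1=O | intermediate
11 | 5-O-trifluoromethanesulfonate of 7 | O=S(=O)(OC[C@H]1O[C@@H]2OC(C)(C)O[C@@H]2[C@@H]1CC(=O)OC(C)(C)C)C(F)(F)F | intermediate
12 | (2S,5R)-2-tert-butyl-5-methyl-1,3-dioxolan-4-one with the 5-deoxy-ribofuranos-5-yl residue of 7 at C5 | C[C@]1(C[C@H]2O[C@@H]3OC(C)(C)O[C@@H]3[C@@H]2CC(=O)OC(C)(C)C)O[C@H](C(C)(C)C)OC1=O | intermediate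
13 | (R)-2-hydroxy-N-methoxy-N,2-dimethyl-3-(ribofuranos-4-yl)propanamide (Weinreb amide) | CON(C)C(=O)[C@](C)(O)C[C@H]1O[C@@H]2OC(C)(C)O[C@@H]2[C@@H]1CC(=O)OC(C)(C)C | intermediate
14 | (±)-but-3-yne-1,2-diol | C#CC(O)CO | starting material
15 | (±)-1-(tert-butyldiphenylsilyloxy)but-3-yn-2-ol | C#CC(O)CO[Si](c1ccccc1)(c1ccccc1)C(C)(C)C | intermediate
16 | hydroxy ynone (C1 ketone, C2≡C3, C4 carbinol, free C10 hydroxyl) | CC(C)(C)[Si](c1ccccc1)(c1ccccc1)OCC(O)C#CC(=O)[C@](C)(O)C[C@H]1O[C@@H]2OC(C)(C)O[C@@H]2[C@@H]1CC(=O)OC(C)(C)C | intermediate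
17 | 3(2H)-furanone carbinol (C10 R; C4 carbinol; furanose still protected) | CC(C)(C)[Si](c1ccccc1)(c1ccccc1)OCC(O)C1=CC(=O)[C@@](C)(C[C@H]2O[C@@H]3OC(C)(C)O[C@@H]3[C@@H]2CC(=O)OC(C)(C)C)O1 | intermediate
18 | C4 chloride of 17 | CC(C)(C)[Si](c1ccccc1)(c1ccccc1)OCC(Cl)C1=CC(=O)[C@@](C)(C[C@H]2O[C@@H]3OC(C)(C)O[C@@H]3[C@@H]2CC(=O)OC(C)(C)C)O1 | intermediate
19 | bicyclic 6,12-lactone lactol (C5 hemiacetal with O8) | O=C1C[C@H]2[C@@H](O1)C(O)O[C@@H]2C[C@@]3(C)OC(=CC3=O)C(Cl)CO[Si](c4ccccc4)(c4ccccc4)C(C)(C)C | intermediate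
20 | lactone diol (C5 and C8 hydroxyls) | O=C1C[C@@H]([C@@H](O1)CO)[C@H](O)C[C@@]2(C)OC(=CC2=O)C(Cl)CO[Si](c3ccccc3)(c3ccccc3)C(C)(C)C | intermediate
21 | C5 thioacetate | O=C1C[C@@H]([C@@H](O1)CSC(C)=O)[C@H](O)C[C@@]2(C)OC(=CC2=O)C(Cl)CO[Si](c3ccccc3)(c3ccccc3)C(C)(C)C | intermediate
22 | 8-O-triethylsilyl ether of 21 | O=C1C[C@@H]([C@@H](O1)CSC(C)=O)[C@H](O[Si](CC)(CC)CC)C[C@@]2(C)OC(=CC2=O)C(Cl)CO[Si](c3ccccc3)(c3ccccc3)C(C)(C)C | intermediate
23 | C5 thiol | O=C1C[C@@H]([C@@H](O1)CS)[C@H](O[Si](CC)(CC)CC)C[C@@]2(C)OC(=CC2=O)C(Cl)CO[Si](c3ccccc3)(c3ccccc3)C(C)(C)C | intermediate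
24 | ten-membered cyclic sulfide (C4–S–C5) | O=C1C[C@H]2[C@@H](O1)CSC(CO[Si](c4ccccc4)(c4ccccc4)C(C)(C)C)C3=CC(=O)[C@@](C)(C[C@H]2O[Si](CC)(CC)CC)O3 | intermediate
25 | α-chloro sulfide (chlorine at C4) | O=C1C[C@H]2[C@@H](O1)CSC(Cl)(CO[Si](c4ccccc4)(c4ccccc4)C(C)(C)C)C3=CC(=O)[C@@](C)(C[C@H]2O[Si](CC)(CC)CC)O3 | intermediate
26 | α-chloro sulfone (chlorine at C4) | O=C1C[C@H]2[C@@H](O1)CS(=O)(=O)C(Cl)(CO[Si](c4ccccc4)(c4ccccc4)C(C)(C)C)C3=CC(=O)[C@@](C)(C[C@H]2O[Si](CC)(CC)CC)O3 | intermediate
27 | seco hydroxy acid of 26 (present as the lithium carboxylate) | OC(=O)C[C@H]1[C@@H](O)CS(=O)(=O)C(Cl)(CO[Si](c2ccccc2)(c2ccccc2)C(C)(C)C)C3=CC(=O)[C@@](C)(C[C@H]1O[Si](CC)(CC)CC)O3 | intermediate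
28 | episulfone (thiirane 1,1-dioxide across C4–C5; present as the carboxylate) | OC(=O)C[C@H]1[C@@H](O)C4C(CO[Si](c2ccccc2)(c2ccccc2)C(C)(C)C)(C3=CC(=O)[C@@](C)(C[C@H]1O[Si](CC)(CC)CC)O3)S4(=O)=O | intermediate
29 | ring-contracted hydroxy acid with the C4=C5 alkene (present as the carboxylate) | OC(=O)C[C@H]1[C@@H](O)/C=C(/CO[Si](c2ccccc2)(c2ccccc2)C(C)(C)C)C3=CC(=O)[C@@](C)(C[C@H]1O[Si](CC)(CC)CC)O3 | intermediate
30 | nine-membered furanone lactone (11,13-dihydro, 8-O-TES, 15-O-TBDPS) | O=C1C[C@H]2[C@@H](O1)/C=C(/CO[Si](c4ccccc4)(c4ccccc4)C(C)(C)C)C3=CC(=O)[C@@](C)(C[C@H]2O[Si](CC)(CC)CC)O3 | intermediate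
31 | Mannich base (C11 dimethylaminomethyl) | O=C1C(CN(C)C)[C@H]2[C@@H](O1)/C=C(/CO[Si](c4ccccc4)(c4ccccc4)C(C)(C)C)C3=CC(=O)[C@@](C)(C[C@H]2O[Si](CC)(CC)CC)O3 | intermediate
32 | α-methylene lactone (8-O-TES, 15-O-TBDPS) | O=C1C(=C)[C@H]2[C@@H](O1)/C=C(/CO[Si](c4ccccc4)(c4ccccc4)C(C)(C)C)C3=CC(=O)[C@@](C)(C[C@H]2O[Si](CC)(CC)CC)O3 | intermediate
33 | C8 alcohol (15-O-TBDPS) | O=C1C(=C)[C@H]2[C@@H](O1)/C=C(/CO[Si](c4ccccc4)(c4ccccc4)C(C)(C)C)C3=CC(=O)[C@@](C)(C[C@H]2O)O3 | intermediate
34 | (E)-2-methylbut-2-enoyl chloride (tigloyl chloride) | C/C=C(\C)C(=O)Cl | starting material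
35 | 8-O-tigloyl ester (15-O-TBDPS) | O=C1C(=C)[C@H]2[C@@H](O1)/C=C(/CO[Si](c4ccccc4)(c4ccccc4)C(C)(C)C)C3=CC(=O)[C@@](C)(C[C@H]2OC(=O)/C(C)=C/C)O3 | intermediate
36 | target | C=C1C(=O)O[C@H]2/C=C(/CO)C3=CC(=O)[C@@](C)(C[C@@H](OC(=O)/C(C)=C/C)[C@@H]12)O3 | target

Total step count: 22. Longest linear sequence: 20 steps (from 1: steps 1–4, 6–8 and 10–22).

Steps most likely to fail

1. Step 18 (ring contraction). With the lactone opened, the C6 alkoxide next to the sulfone may fragment by retro-aldol cleavage of C5–C6, or it may slow deprotonation at C5 so that the furanone is degraded first. Fallback: the same contraction on a masked substrate. From 26, the lactone is saponified as before and the crude seco acid is silylated with N,O-bis(trimethylsilyl)acetamide to the O6-trimethylsilyl ether trimethylsilyl ester F1. KOt-Bu (THF, −78 → −20 °C) should cleave the silyl ester and effect the Ramberg–Bäcklund contraction to the ring-contracted O6-silylated acid F2. Citric acid in MeOH should remove the trimethylsilyl ether while the hindered triethylsilyl ether at O8 stays, and the hydroxy acid lactonises to 30, where the route is rejoined.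

2. Step 16 (macrocyclisation). Intermolecular thioether formation may outrun closure of the ten-membered ring, or methoxide may eliminate HCl at C4. Fallback: from 22, potassium thioacetate (DMF, rt) displaces the chloride to give the bis(thioacetate) F3. Methanolysis (K2CO3, MeOH) and oxidation with iodine at high dilution should close the eleven-membered cyclic disulfide F4, since reversible S–S formation corrects oligomers. Desulfurisation with tris(diethylamino)phosphine (benzene, rt) should contract F4 to sulfide 24.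

3. Step 7 (alkylation with the hindered triflate). Slow substitution at the β-branched, β-oxygenated primary carbon may let the thermally labile dioxolanone enolate decompose, or the triflate may eliminate. Fallback: from aldehyde 6, isolated after the periodic acid stage, aldol addition of the lithium enolate of 10 (THF, −78 °C, again anti to the tert-butyl group) should give the C9 carbinol F5. Its imidazole-1-carbothioate F6 (thiocarbonyldiimidazole, DMAP, 60 °C) is deoxygenated with Bu3SnH/AIBN (Barton–McCombie) to give 12.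

Further compounds
F1 | step 18 | O6-trimethylsilyl ether trimethylsilyl ester of seco acid 27 | C[Si](C)(C)OC(=O)C[C@H]1[C@@H](O[Si](C)(C)C)CS(=O)(=O)C(Cl)(CO[Si](c2ccccc2)(c2ccccc2)C(C)(C)C)C3=CC(=O)[C@@](C)(C[C@H]1O[Si](CC)(CC)CC)O3
F2 | step 18 | ring-contracted O6-trimethylsilyl hydroxy acid | OC(=O)C[C@H]1[C@@H](O[Si](C)(C)C)/C=C(/CO[Si](c2ccccc2)(c2ccccc2)C(C)(C)C)C3=CC(=O)[C@@](C)(C[C@H]1O[Si](CC)(CC)CC)O3
F3 | step 16 | C4,C5-bis(thioacetate) | O=C1C[C@@H]([C@@H](O1)CSC(C)=O)[C@H](O[Si](CC)(CC)CC)C[C@@]2(C)OC(=CC2=O)C(SC(C)=O)CO[Si](c3ccccc3)(c3ccccc3)C(C)(C)C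
F4 | step 16 | eleven-membered cyclic disulfide (C4–S–S–C5) | O=C1C[C@H]2[C@@H](O1)CSSC(CO[Si](c4ccccc4)(c4ccccc4)C(C)(C)C)C3=CC(=O)[C@@](C)(C[C@H]2O[Si](CC)(CC)CC)O3
F5 | step 7 | aldol adduct of 10 and 6 (C9 carbinol) | C[C@]1(C(O)[C@H]2O[C@@H]3OC(C)(C)O[C@@H]3[C@@H]2CC(=O)OC(C)(C)C)O[C@H](C(C)(C)C)OC1=O
F6 | step 7 | C9 O-(imidazole-1-carbothioate) of F5 | C[C@]1(C(OC(=S)n2ccnc2)[C@H]3O[C@@H]4OC(C)(C)O[C@@H]4[C@@H]3CC(=O)OC(C)(C)C)O[C@H](C(C)(C)C)OC1=O
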